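**Plan**

- Target 29 is a 5,10-cis-fused bicyclic diterpenoid acid. Labels used: C1–C10 ring carbons, C11–C16 side chain, C17 exocyclic methylene carbon, C18 methyl on C4, C19 oxymethyl carbon on C4, C20 methyl on C10; TBS = tert-butyldimethylsilyl.
- Rings A and B show oxygen on C3, a quaternary C4 bearing CH3 and CH2O, H5 syn to C20, and a C8=C17 methylene. This is the pattern left when an epoxide opens at C4 into a chain with a Z C5=C10 olefin and an allylsilane at C8/C9 ends the cascade.
- Retrosynthesis: the allyl ester, C19 acetate and C3 ketone are adjusted last; C4–C5 and C9–C10 are cut together to the open-chain epoxy allylsilane 24; the chain is then cut at C13–C16, C14–C15, C11–C12, C8–C17 and C6–C7, back to neryl acetate.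
- Forward: the chain grows from the epoxide end to the enoate end (steps 1–14), rings A and B close together in step 15, and four steps set the oxidation state and the esters.
- Stereochemistry: C3 and C4 come from a Sharpless epoxidation (absolute); C5 and C10 from anti addition across the Z olefin of the neryl unit; C9 from the E allylsilane (C11 cis to C7) through a chair ring B; the 13Z enoate from syn carbocupration of an ynoate.

Key step: step 15

Remark: commercial neryl acetate of high 2Z purity is assumed; any geranyl isomer would enter the trans-fused series and must be removed before step 1.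

**Route**

Step 1
Reactants: 1 neryl acetate
Product: 2 (2Z,6E)-8-hydroxy-3,7-dimethylocta-2,6-dien-1-yl acetate
Conditions: SeO2 (cat.), t-BuOOH, salicylic acid (cat.), CH2Cl2, rt
Reagents that add atoms: tert-butyl hydroperoxide, CC(C)(C)OO (its oxygen is passed on by SeO2)
Why: SeO2-catalysed allylic oxidation (ene reaction, then [2,3]-sigmatropic shift) should hydroxylate the E-methyl of the terminal trisubstituted olefin, the olefin next to the acetate being deactivated, so the future C19 oxygen enters with E geometry.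

Step 2
Reactants: 2 (2Z,6E)-8-hydroxy-3,7-dimethylocta-2,6-dien-1-yl acetate
Product: 3 (2Z)-5-[(2S,3S)-3-(hydroxymethyl)-3-methyloxiran-2-yl]-3-methylpent-2-en-1-yl acetate
Conditions: Ti(OiPr)4, L-(+)-diethyl tartrate, t-BuOOH, 4 Å MS, CH2Cl2, −20 °C
Reagents that add atoms: tert-butyl hydroperoxide, CC(C)(C)OO
Why: Sharpless asymmetric epoxidation acts only on the allylic alcohol, and with L-(+)-diethyl tartrate an (E)-2-methylalk-2-en-1-ol is expected to give the (2S,3S)-epoxy alcohol, which fixes the future C3 and C4 in absolute terms.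

Step 3
Reactants: 3 epoxy alcohol
Product: 4 (2Z)-5-[(2S,3S)-3-(TBSOCH2)-3-methyloxiran-2-yl]-3-methylpent-2-en-1-yl acetate
Conditions: TBSCl, imidazole, DMF, 0 °C to rt
Reagents that add atoms: tert-butyldimethylsilyl chloride, CC(C)(C)[Si](C)(C)Cl
Why: Standard silylation of a primary alcohol; the silyl ether withstands the bases, hydrides and organometallics ahead and, unlike an ester, cannot capture the C4 cation in the cyclisation.

Step 4
Reactants: 4 silyl ether acetate
Product: 5 (2Z)-5-[(2S,3S)-3-(TBSOCH2)-3-methyloxiran-2-yl]-3-methylpent-2-en-1-ol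
Conditions: K2CO3, MeOH, 0 °C
Reagents that add atoms: none
Why: Base-catalysed transesterification frees the allylic alcohol, while the silyl ether blocks Payne rearrangement of the epoxide.

Step 5
Reactants: 5 allylic alcohol
Product: 7 (2Z)-1-bromo-5-[(2S,3S)-3-(TBSOCH2)-3-methyloxiran-2-yl]-3-methylpent-2-ene, via allylic mesylate 6 (not isolated)
Conditions: MsCl, Et3N, THF, −40 °C; then LiBr, THF, 0 °C
Reagents that add atoms: lithium bromide, [Li+].[Br-]
Why: Mesylation followed by SN2 displacement with bromide at the primary allylic carbon is the usual non-acidic way to prenyl-type bromides and should leave the Z olefin and the epoxide untouched.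

Step 6
Reactants: 7 allylic bromide; 8 methyl acetoacetate
Product: 10 methyl (6Z)-9-[(2S,3S)-3-(TBSOCH2)-3-methyloxiran-2-yl]-7-methyl-3-oxonon-6-enoate, via dianion of methyl acetoacetate 9 (not isolated)
Conditions: NaH, THF, 0 °C; n-BuLi, 0 °C; then 7, 0 °C
Reagents that add atoms: none
Why: Alkylation of the acetoacetate dianion occurs at the more basic terminal carbon (SN2 on the allylic bromide), forming C6–C7 and leaving a β-keto ester whose ketone is C8.

Step 7
Reactants: 10 β-keto ester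
Product: 11 methyl (2E,6Z)-9-[(2S,3S)-3-(TBSOCH2)-3-methyloxiran-2-yl]-7-methyl-3-(trifluoromethylsulfonyloxy)nona-2,6-dienoate
Conditions: Tf2O, aq. Me4NOH, toluene, 0–5 °C
Reagents that add atoms: triflic anhydride, O=S(=O)(OS(=O)(=O)C(F)(F)F)C(F)(F)F
Why: Enol triflation under non-chelating conditions: with the tetramethylammonium counter-ion the enolate reacts from its extended form, so O-sulfonylation should give the (2E)-triflate (TfO trans to CO2Me, hence C7 cis to C11), the geometry that later decides C9.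

Step 8
Reactants: 11 enol triflate; 12 (trimethylsilyl)methylmagnesium chloride
Product: 13 methyl (2E,6Z)-9-[(2S,3S)-3-(TBSOCH2)-3-methyloxiran-2-yl]-7-methyl-3-[(trimethylsilyl)methyl]nona-2,6-dienoate
Conditions: Pd(PPh3)4 (cat.), THF/Et2O, 0 °C to rt
Reagents that add atoms: none
Why: Kumada coupling: zerovalent palladium inserts into the C8–OTf bond, and transmetalation and reductive elimination proceed with retention of olefin geometry, so the silicon-bearing C17 ends trans to the ester.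

Step 9
Reactants: 13 allylsilane ester
Product: 14 (2E,6Z)-9-[(2S,3S)-3-(TBSOCH2)-3-methyloxiran-2-yl]-7-methyl-3-[(trimethylsilyl)methyl]nona-2,6-dien-1-ol
Conditions: i-Bu2AlH, CH2Cl2, −78 °C
Reagents that add atoms: none
Why: Hydride reduction of the enoate by 1,2-addition gives the allylic alcohol at a temperature at which the hindered trisubstituted epoxide should not be opened.

Step 10
Reactants: 14 allylic alcohol
Product: 16 (2E,6Z)-1-bromo-9-[(2S,3S)-3-(TBSOCH2)-3-methyloxiran-2-yl]-7-methyl-3-[(trimethylsilyl)methyl]nona-2,6-diene, via allylic mesylate 15 (not isolated)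
Conditions: MsCl, Et3N, THF, −40 °C; then LiBr, THF, −20 to 0 °C
Reagents that add atoms: lithium bromide, [Li+].[Br-]
Why: The same mesylate-to-bromide SN2 sequence as in step 5; low temperature and immediate use are meant to keep the silicon-stabilised allylic system from ionising.

Step 11
Reactants: 16 allylic bromide; 17 1-(trimethylsilyl)propyne
Product: 19 (5E,9Z)-12-[(2S,3S)-3-(TBSOCH2)-3-methyloxiran-2-yl]-10-methyl-1-(trimethylsilyl)-6-[(trimethylsilyl)methyl]dodeca-5,9-dien-1-yne, via 3-lithio-1-(trimethylsilyl)propyne 18 (not isolated)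
Conditions: 17, n-BuLi, THF, −78 to −30 °C; then 16, −78 to −20 °C
Reagents that add atoms: none
Why: Propargylation (SN2 at the primary allylic bromide) forms C11–C12, the alkynyl silyl group steering the ambident anion to the propargyl rather than the allenyl product.

Step 12
Reactants: 19 silyl enyne
Product: 20 (5E,9Z)-12-[(2S,3S)-3-(TBSOCH2)-3-methyloxiran-2-yl]-10-methyl-6-[(trimethylsilyl)methyl]dodeca-5,9-dien-1-yne
Conditions: K2CO3, MeOH, rt
Reagents that add atoms: none
Why: Methanolysis (protodesilylation) cleaves only the C(sp)–Si bond; the allylsilane, the silyl ether and the epoxide are stable to K2CO3 in methanol.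

Step 13
Reactants: 20 terminal alkyne
Product: 22 allyl (6E,10Z)-13-[(2S,3S)-3-(TBSOCH2)-3-methyloxiran-2-yl]-11-methyl-7-[(trimethylsilyl)methyl]trideca-6,10-dien-2-ynoate, via lithium acetylide 21 (not isolated)
Conditions: n-BuLi, THF, −78 °C; then ClCO2CH2CH=CH2, −78 to −20 °C
Reagents that add atoms: allyl chloroformate, C=CCOC(Cl)=O
Why: Deprotonation of the terminal alkyne and C-acylation of the acetylide with the chloroformate give the ynoate (C14–C15); the allyl ester is chosen because it can be removed at the end under neutral conditions.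

Step 14
Reactants: 22 ynoate
Product: 24 allyl (2Z,6E,10Z)-13-[(2S,3S)-3-(TBSOCH2)-3-methyloxiran-2-yl]-3,11-dimethyl-7-[(trimethylsilyl)methyl]trideca-2,6,10-trienoate, via alkenylcuprate 23 (not isolated)
Conditions: Me2CuLi (from MeLi, CuI), THF, −78 °C; then MeOH, −78 °C
Reagents that add atoms: lithium dimethylcuprate, [Li+].C[Cu-]C (made from methyllithium, [Li]C, and CuI)
Why: Conjugate addition of the cuprate to the ynoate is a syn carbocupration, and protonation of the alkenylcuprate with retention at −78 °C puts the new methyl C16 cis to H14, i.e. C12 cis to the ester (13Z); the low temperature suppresses equilibration through the allenoate and attack on the epoxide or the allyl ester.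

Step 15
Reactants: 24 epoxy allylsilane trienoate
Product: 25 allyl (2Z)-5-[(1S,4aS,5R,6S,8aR)-5-(TBSOCH2)-6-hydroxy-5,8a-dimethyl-2-methylidenedecahydronaphthalen-1-yl]-3-methylpent-2-enoate
Conditions: MeAlCl2 (3 equiv), CH2Cl2, −78 °C; then Et3N, aq. NaHCO3
Reagents that add atoms: none
Why: MeAlCl2 binds the epoxide oxygen and the C4–O bond ionises at the tertiary carbon as C5 of the Z olefin attacks C4 anti to the departing oxygen; the charge developing at C10 is taken up by C9 of the allylsilane, and the β-silyl-stabilised charge at C8 is quenched by loss of the Me3Si group, leaving the C8=C17 methylene as the only olefin isomer. The closest known reaction type is the Lewis-acid epoxy-polyene (cation–olefin) cyclisation with allylsilane termination, here in its Z-olefin variant. Ring A closes 6-endo (both carbons of C5=C10 and both epoxide carbons lie in the ring) and ring B closes 6-endo with respect to C8=C9. C3 keeps the epoxide configuration and C4 is the inverted epoxide carbon (CH2OTBS equatorial, trans to H5); C5 and C10 arise by anti addition across the Z olefin in a chair that places C18 and C20 syn-diaxial and so relays the epoxide chirality to a cis fusion with H5 syn to C20; C9 follows from the E allylsilane, whose C11 (cis to C7) takes the axial site of a chair ring B on the face of C20. The step needs chair–chair folding and a complete cascade before the Lewis acid isomerises the epoxide; the strongly nucleophilic allylsilane terminator, the conjugated and Lewis-acid-bound enoate as a non-nucleophilic spectator, and excess MeAlCl2 at −78 °C (to offset the slower ionisation caused by the C19 oxygen) are meant to secure this.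

Step 16
Reactants: 25 bicyclic alcohol
Product: 26 allyl (2Z)-5-[(1S,4aS,5R,8aR)-5-(TBSOCH2)-5,8a-dimethyl-2-methylidene-6-oxodecahydronaphthalen-1-yl]-3-methylpent-2-enoate
Conditions: Dess–Martin periodinane, NaHCO3, CH2Cl2, rt
Reagents that add atoms: none
Why: Dess–Martin oxidation of the secondary alcohol under buffered conditions; the new ketone is flanked by quaternary C4 and the C2 methylene, so no stereocentre can epimerise.

Step 17
Reactants: 26 silyloxy ketone
Product: 27 allyl (2Z)-5-[(1S,4aS,5R,8aR)-5-(hydroxymethyl)-5,8a-dimethyl-2-methylidene-6-oxodecahydronaphthalen-1-yl]-3-methylpent-2-enoate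
Conditions: HF·pyridine, pyridine, THF, 0 °C to rt
Reagents that add atoms: none
Why: Fluoride cleavage of the Si–O bond with buffered HF·pyridine avoids the basic conditions under which the β-hydroxy ketone could lose formaldehyde by retro-aldol reaction.

Step 18
Reactants: 27 hydroxy ketone
Product: 28 allyl (2Z)-5-[(1S,4aS,5R,8aR)-5-(acetoxymethyl)-5,8a-dimethyl-2-methylidene-6-oxodecahydronaphthalen-1-yl]-3-methylpent-2-enoate
Conditions: Ac2O, pyridine, DMAP (cat.), CH2Cl2, 0 °C to rt
Reagents that add atoms: acetic anhydride, CC(=O)OC(C)=O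
Why: DMAP-catalysed acylation of the primary alcohol installs the acetate and removes the retro-aldol liability.

Step 19
Reactants: 28 acetoxy ketone allyl ester
Product: 29 (2Z)-5-[(1S,4aS,5R,8aR)-5-(acetoxymethyl)-5,8a-dimethyl-2-methylidene-6-oxodecahydronaphthalen-1-yl]-3-methylpent-2-enoic acid
Conditions: Pd(PPh3)4 (cat.), morpholine, THF, rt
Reagents that add atoms: none
Why: Tsuji–Trost deallylation: zerovalent palladium ionises the allyl ester to a π-allyl complex that morpholine intercepts, freeing the acid under neutral conditions that spare the acetate, the ketone, the exocyclic olefin and the Z enoate.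

**Compound list**

1 | neryl acetate, (2Z)-3,7-dimethylocta-2,6-dien-1-yl acetate | CC(C)=CCC/C(C)=C\COC(C)=O | starting material
2 | (2Z,6E)-8-hydroxy-3,7-dimethylocta-2,6-dien-1-yl acetate | OC/C(C)=C/CC/C(C)=C\COC(C)=O | intermediate
3 | (2Z)-5-[(2S,3S)-3-(hydroxymethyl)-3-methyloxiran-2-yl]-3-methylpent-2-en-1-yl acetate | OC[C@]1(C)O[C@H]1CC/C(C)=C\COC(C)=O | intermediate
4 | (2Z)-5-[(2S,3S)-3-(TBSOCH2)-3-methyloxiran-2-yl]-3-methylpent-2-en-1-yl acetate | CC(C)(C)[Si](C)(C)OC[C@]1(C)O[C@H]1CC/C(C)=C\COC(C)=O | intermediate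
5 | (2Z)-5-[(2S,3S)-3-(TBSOCH2)-3-methyloxiran-2-yl]-3-methylpent-2-en-1-ol | CC(C)(C)[Si](C)(C)OC[C@]1(C)O[C@H]1CC/C(C)=C\CO | intermediate
6 | methanesulfonate of 5 (formed in the flask) | CC(C)(C)[Si](C)(C)OC[C@]1(C)O[C@H]1CC/C(C)=C\COS(C)(=O)=O | intermediate
7 | (2Z)-1-bromo-5-[(2S,3S)-3-(TBSOCH2)-3-methyloxiran-2-yl]-3-methylpent-2-ene | CC(C)(C)[Si](C)(C)OC[C@]1(C)O[C@H]1CC/C(C)=C\CBr | intermediate
8 | methyl acetoacetate | COC(=O)CC(C)=O | starting material
9 | sodium lithium dianion of methyl acetoacetate (formed in the flask) | [CH2-]C(=O)[CH-]C(=O)OC.[Na+].[Li+] | intermediate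
10 | methyl (6Z)-9-[(2S,3S)-3-(TBSOCH2)-3-methyloxiran-2-yl]-7-methyl-3-oxonon-6-enoate | CC(C)(C)[Si](C)(C)OC[C@]1(C)O[C@H]1CC/C(C)=C\CCC(=O)CC(=O)OC | intermediate
11 | methyl (2E,6Z)-9-[(2S,3S)-3-(TBSOCH2)-3-methyloxiran-2-yl]-7-methyl-3-(trifluoromethylsulfonyloxy)nona-2,6-dienoate | CC(C)(C)[Si](C)(C)OC[C@]1(C)O[C@H]1CC/C(C)=C\CC/C(OS(=O)(=O)C(F)(F)F)=C\C(=O)OC | intermediate
12 | (trimethylsilyl)methylmagnesium chloride | C[Si](C)(C)C[Mg]Cl | starting material
13 | methyl (2E,6Z)-9-[(2S,3S)-3-(TBSOCH2)-3-methyloxiran-2-yl]-7-methyl-3-[(trimethylsilyl)methyl]nona-2,6-dienoate | CC(C)(C)[Si](C)(C)OC[C@]1(C)O[C@H]1CC/C(C)=C\CC/C(C[Si](C)(C)C)=C\C(=O)OC | intermediate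
14 | (2E,6Z)-9-[(2S,3S)-3-(TBSOCH2)-3-methyloxiran-2-yl]-7-methyl-3-[(trimethylsilyl)methyl]nona-2,6-dien-1-ol | CC(C)(C)[Si](C)(C)OC[C@]1(C)O[C@H]1CC/C(C)=C\CC/C(C[Si](C)(C)C)=C\CO | intermediate
15 | methanesulfonate of 14 (formed in the flask) | CC(C)(C)[Si](C)(C)OC[C@]1(C)O[C@H]1CC/C(C)=C\CC/C(C[Si](C)(C)C)=C\COS(C)(=O)=O | intermediate
16 | (2E,6Z)-1-bromo-9-[(2S,3S)-3-(TBSOCH2)-3-methyloxiran-2-yl]-7-methyl-3-[(trimethylsilyl)methyl]nona-2,6-diene | CC(C)(C)[Si](C)(C)OC[C@]1(C)O[C@H]1CC/C(C)=C\CC/C(C[Si](C)(C)C)=C\CBr | intermediate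
17 | 1-(trimethylsilyl)propyne | CC#C[Si](C)(C)C | starting material
18 | 3-lithio-1-(trimethylsilyl)propyne (formed in the flask) | [Li]CC#C[Si](C)(C)C | intermediate
19 | (5E,9Z)-12-[(2S,3S)-3-(TBSOCH2)-3-methyloxiran-2-yl]-10-methyl-1-(trimethylsilyl)-6-[(trimethylsilyl)methyl]dodeca-5,9-dien-1-yne | CC(C)(C)[Si](C)(C)OC[C@]1(C)O[C@H]1CC/C(C)=C\CC/C(C[Si](C)(C)C)=C\CCC#C[Si](C)(C)C | intermediate
20 | (5E,9Z)-12-[(2S,3S)-3-(TBSOCH2)-3-methyloxiran-2-yl]-10-methyl-6-[(trimethylsilyl)methyl]dodeca-5,9-dien-1-yne | CC(C)(C)[Si](C)(C)OC[C@]1(C)O[C@H]1CC/C(C)=C\CC/C(C[Si](C)(C)C)=C\CCC#C | intermediate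
21 | lithium acetylide of 20 (formed in the flask) | CC(C)(C)[Si](C)(C)OC[C@]1(C)O[C@H]1CC/C(C)=C\CC/C(C[Si](C)(C)C)=C\CCC#C[Li] | intermediate
22 | allyl (6E,10Z)-13-[(2S,3S)-3-(TBSOCH2)-3-methyloxiran-2-yl]-11-methyl-7-[(trimethylsilyl)methyl]trideca-6,10-dien-2-ynoate | CC(C)(C)[Si](C)(C)OC[C@]1(C)O[C@H]1CC/C(C)=C\CC/C(C[Si](C)(C)C)=C\CCC#CC(=O)OCC=C | intermediate
23 | lithium methyl(alkenyl)cuprate, the C14-cuprio syn adduct of 22 (formed in the flask) | CC(C)(C)[Si](C)(C)OC[C@]1(C)O[C@H]1CC/C(C)=C\CC/C(C[Si](C)(C)C)=C\CC/C(C)=C(\C(=O)OCC=C)[Cu-]C.[Li+] | intermediate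
24 | allyl (2Z,6E,10Z)-13-[(2S,3S)-3-(TBSOCH2)-3-methyloxiran-2-yl]-3,11-dimethyl-7-[(trimethylsilyl)methyl]trideca-2,6,10-trienoate | CC(C)(C)[Si](C)(C)OC[C@]1(C)O[C@H]1CC/C(C)=C\CC/C(C[Si](C)(C)C)=C\CC/C(C)=C\C(=O)OCC=C | intermediate
25 | allyl (2Z)-5-[(1S,4aS,5R,6S,8aR)-5-(TBSOCH2)-6-hydroxy-5,8a-dimethyl-2-methylidenedecahydronaphthalen-1-yl]-3-methylpent-2-enoate | C=C1CC[C@H]2[C@](C)(CC[C@H](O)[C@@]2(C)CO[Si](C)(C)C(C)(C)C)[C@H]1CC/C(C)=C\C(=O)OCC=C | intermediate
26 | allyl (2Z)-5-[(1S,4aS,5R,8aR)-5-(TBSOCH2)-5,8a-dimethyl-2-methylidene-6-oxodecahydronaphthalen-1-yl]-3-methylpent-2-enoate | C=C1CC[C@H]2[C@](C)(CCC(=O)[C@@]2(C)CO[Si](C)(C)C(C)(C)C)[C@H]1CC/C(C)=C\C(=O)OCC=C | intermediate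
27 | allyl (2Z)-5-[(1S,4aS,5R,8aR)-5-(hydroxymethyl)-5,8a-dimethyl-2-methylidene-6-oxodecahydronaphthalen-1-yl]-3-methylpent-2-enoate | C=C1CC[C@H]2[C@](C)(CCC(=O)[C@@]2(C)CO)[C@H]1CC/C(C)=C\C(=O)OCC=C | intermediate
28 | allyl (2Z)-5-[(1S,4aS,5R,8aR)-5-(acetoxymethyl)-5,8a-dimethyl-2-methylidene-6-oxodecahydronaphthalen-1-yl]-3-methylpent-2-enoate | C=C1CC[C@H]2[C@](C)(CCC(=O)[C@@]2(C)COC(C)=O)[C@H]1CC/C(C)=C\C(=O)OCC=C | intermediate
29 | (2Z)-5-[(1S,4aS,5R,8aR)-5-(acetoxymethyl)-5,8a-dimethyl-2-methylidene-6-oxodecahydronaphthalen-1-yl]-3-methylpent-2-enoic acid | C=C1CC[C@H]2[C@](C)(CCC(=O)[C@@]2(C)COC(C)=O)[C@H]1CC/C(C)=C\C(=O)O | target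

**Step count**

Total step count: 19.
Longest linear sequence: 19 steps (1 to 29); compounds 8, 12 and 17 are commercial and enter directly.

**Steps most likely to fail**

1. Step 15. Ring B may close through a boat-like array instead of the chair, because the Z olefin attaches the C6–C9 tether axially to ring A; C9 would then form with the opposite configuration while the rest of the cascade is unchanged. The fallback exchanges the one stereochemical input that is independent of the epoxide and of the Z olefin, the C8=C9 geometry, so that the same boat-like closure delivers the required C9. It sets out from keto ester 10 and returns at 25. Triflation of 10 through the chelated lithium enolate (Tf2O, aq. LiOH, toluene) would give the (2Z,6Z)-enol triflate F1. Coupling with 12 under Pd(PPh3)4 would give the (2Z,6Z)-allylsilane ester F2, and i-Bu2AlH the allylic alcohol F3. MsCl/Et3N would give the mesylate F4 and LiBr the bromide F5. Alkylation with 18 would give the silyl enyne F6, and K2CO3 in methanol the terminal alkyne F7. n-BuLi would give the acetylide F8, and allyl chloroformate the ynoate F9. Me2CuLi would add syn to give the alkenylcuprate F10, protonated at −78 °C to the (2Z,6Z,10Z)-trienoate F11. Cyclisation of F11 with MeAlCl2 would then give 25.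

2. Step 7. Part of the enolate may react through a metal-chelated or equilibrated form and give the Z enol triflate, which would carry the wrong C8=C9 geometry into the cyclisation; Tf2O may also attack the epoxide. The fallback builds the same olefin by a stereospecific syn carbocupration and avoids triflic anhydride. It sets out from bromide 7 and returns at 13. Alkylation of 7 with 18 would give the silyl enyne F12, and K2CO3 in methanol the terminal alkyne F13. n-BuLi would give the acetylide F14, and methyl chloroformate the ynoate F15. The cuprate F16, made from 12 and CuI, would add syn at −78 °C to give the alkenylcuprate F17, and protonation with retention would give 13 with C7 cis to the ester by construction.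

3. Step 11. The strongly basic propargyllithium may trigger 1,4-elimination of bromide and the silyl group to a 1,3-diene, or attack in the SN2′ sense, instead of substituting at C11. The fallback uses a softer stabilised carbanion and makes the C13=C14 olefin by enol-derivative coupling instead of carbocupration. It sets out from bromide 16 and returns at 24. The dianion of allyl acetoacetate F18 (NaH, then n-BuLi) would alkylate 16 to the keto ester F19. Non-chelating enol phosphorylation (ClP(O)(OEt)2, Et3N, DMAP, DMPU) would give the (2E)-enol phosphate F20, and Me2CuLi would replace the phosphate by methyl with retention to give 24.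

Further compounds
F1 | step 15 | methyl (2Z,6Z)-9-[(2S,3S)-3-(TBSOCH2)-3-methyloxiran-2-yl]-7-methyl-3-(trifluoromethylsulfonyloxy)nona-2,6-dienoate | CC(C)(C)[Si](C)(C)OC[C@]1(C)O[C@H]1CC/C(C)=C\CC/C(OS(=O)(=O)C(F)(F)F)=C/C(=O)OC
F2 | step 15 | methyl (2Z,6Z)-9-[(2S,3S)-3-(TBSOCH2)-3-methyloxiran-2-yl]-7-methyl-3-[(trimethylsilyl)methyl]nona-2,6-dienoate | CC(C)(C)[Si](C)(C)OC[C@]1(C)O[C@H]1CC/C(C)=C\CC/C(C[Si](C)(C)C)=C/C(=O)OC
F3 | step 15 | (2Z,6Z)-9-[(2S,3S)-3-(TBSOCH2)-3-methyloxiran-2-yl]-7-methyl-3-[(trimethylsilyl)methyl]nona-2,6-dien-1-ol | CC(C)(C)[Si](C)(C)OC[C@]1(C)O[C@H]1CC/C(C)=C\CC/C(C[Si](C)(C)C)=C/CO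
F4 | step 15 | methanesulfonate of F3 (formed in the flask) | CC(C)(C)[Si](C)(C)OC[C@]1(C)O[C@H]1CC/C(C)=C\CC/C(C[Si](C)(C)C)=C/COS(C)(=O)=O
F5 | step 15 | (2Z,6Z)-1-bromo-9-[(2S,3S)-3-(TBSOCH2)-3-methyloxiran-2-yl]-7-methyl-3-[(trimethylsilyl)methyl]nona-2,6-diene | CC(C)(C)[Si](C)(C)OC[C@]1(C)O[C@H]1CC/C(C)=C\CC/C(C[Si](C)(C)C)=C/CBr
F6 | step 15 | (5Z,9Z)-12-[(2S,3S)-3-(TBSOCH2)-3-methyloxiran-2-yl]-10-methyl-1-(trimethylsilyl)-6-[(trimethylsilyl)methyl]dodeca-5,9-dien-1-yne | CC(C)(C)[Si](C)(C)OC[C@]1(C)O[C@H]1CC/C(C)=C\CC/C(C[Si](C)(C)C)=C/CCC#C[Si](C)(C)C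
F7 | step 15 | (5Z,9Z)-12-[(2S,3S)-3-(TBSOCH2)-3-methyloxiran-2-yl]-10-methyl-6-[(trimethylsilyl)methyl]dodeca-5,9-dien-1-yne | CC(C)(C)[Si](C)(C)OC[C@]1(C)O[C@H]1CC/C(C)=C\CC/C(C[Si](C)(C)C)=C/CCC#C
F8 | step 15 | lithium acetylide of F7 (formed in the flask) | CC(C)(C)[Si](C)(C)OC[C@]1(C)O[C@H]1CC/C(C)=C\CC/C(C[Si](C)(C)C)=C/CCC#C[Li]
F9 | step 15 | allyl (6Z,10Z)-13-[(2S,3S)-3-(TBSOCH2)-3-methyloxiran-2-yl]-11-methyl-7-[(trimethylsilyl)methyl]trideca-6,10-dien-2-ynoate | CC(C)(C)[Si](C)(C)OC[C@]1(C)O[C@H]1CC/C(C)=C\CC/C(C[Si](C)(C)C)=C/CCC#CC(=O)OCC=C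
F10 | step 15 | lithium methyl(alkenyl)cuprate, the C14-cuprio syn adduct of F9 (formed in the flask) | CC(C)(C)[Si](C)(C)OC[C@]1(C)O[C@H]1CC/C(C)=C\CC/C(C[Si](C)(C)C)=C/CC/C(C)=C(\C(=O)OCC=C)[Cu-]C.[Li+]
F11 | step 15 | allyl (2Z,6Z,10Z)-13-[(2S,3S)-3-(TBSOCH2)-3-methyloxiran-2-yl]-3,11-dimethyl-7-[(trimethylsilyl)methyl]trideca-2,6,10-trienoate | CC(C)(C)[Si](C)(C)OC[C@]1(C)O[C@H]1CC/C(C)=C\CC/C(C[Si](C)(C)C)=C/CC/C(C)=C\C(=O)OCC=C
F12 | step 7 | (5Z)-8-[(2S,3S)-3-(TBSOCH2)-3-methyloxiran-2-yl]-6-methyl-1-(trimethylsilyl)oct-5-en-1-yne | CC(C)(C)[Si](C)(C)OC[C@]1(C)O[C@H]1CC/C(C)=C\CCC#C[Si](C)(C)C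
F13 | step 7 | (5Z)-8-[(2S,3S)-3-(TBSOCH2)-3-methyloxiran-2-yl]-6-methyloct-5-en-1-yne | CC(C)(C)[Si](C)(C)OC[C@]1(C)O[C@H]1CC/C(C)=C\CCC#C
F14 | step 7 | lithium acetylide of F13 (formed in the flask) | CC(C)(C)[Si](C)(C)OC[C@]1(C)O[C@H]1CC/C(C)=C\CCC#C[Li]
F15 | step 7 | methyl (6Z)-9-[(2S,3S)-3-(TBSOCH2)-3-methyloxiran-2-yl]-7-methylnon-6-en-2-ynoate | CC(C)(C)[Si](C)(C)OC[C@]1(C)O[C@H]1CC/C(C)=C\CCC#CC(=O)OC
F16 | step 7 | chloromagnesium bis[(trimethylsilyl)methyl]cuprate (formed in the flask from 12 and CuI) | C[Si](C)(C)C[Cu-]C[Si](C)(C)C.[Mg+]Cl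
F17 | step 7 | chloromagnesium alkenylcuprate, the C9-cuprio syn adduct of F15 (formed in the flask) | CC(C)(C)[Si](C)(C)OC[C@]1(C)O[C@H]1CC/C(C)=C\CC/C(C[Si](C)(C)C)=C(\C(=O)OC)[Cu-]C[Si](C)(C)C.[Mg+]Cl
F18 | step 11 | sodium lithium dianion of allyl acetoacetate (formed in the flask) | [CH2-]C(=O)[CH-]C(=O)OCC=C.[Na+].[Li+]
F19 | step 11 | allyl (6E,10Z)-13-[(2S,3S)-3-(TBSOCH2)-3-methyloxiran-2-yl]-11-methyl-3-oxo-7-[(trimethylsilyl)methyl]trideca-6,10-dienoate | CC(C)(C)[Si](C)(C)OC[C@]1(C)O[C@H]1CC/C(C)=C\CC/C(C[Si](C)(C)C)=C\CCC(=O)CC(=O)OCC=C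
F20 | step 11 | allyl (2E,6E,10Z)-3-(diethoxyphosphoryloxy)-13-[(2S,3S)-3-(TBSOCH2)-3-methyloxiran-2-yl]-11-methyl-7-[(trimethylsilyl)methyl]trideca-2,6,10-trienoate | CC(C)(C)[Si](C)(C)OC[C@]1(C)O[C@H]1CC/C(C)=C\CC/C(C[Si](C)(C)C)=C\CC/C(OP(=O)(OCC)OCC)=C\C(=O)OCC=C
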